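Readings and results were generated by integration from invented constants; noise was put on by code.

The autumn run lost electrophile along a straight line: 20.0% had reacted by 20.0 h and 41.3% by 40.0 h, twice as much in twice the time. The spring run, with 4.4 mM of buffer acid against 2.8 mM, stood at 40.4% at that time, a gap of 0.9 percentage points between two readings that each scatter by 0.5 points.

all flasks: electrophile 20 mM; gas 1.5 mM (held)

| flask | buffer base | buffer acid | remark | time |
|---|---|---|---|---|
| autumn | 40 mM | 2.8 mM | run made earlier |  |
| spring | 40 mM | 4.4 mM | run made earlier |  |
| flask | 40.0 mM | 2.00 mM |  | 30 h |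

| run | time / h | electrophile / % | product / % |
|---|---|---|---|
| autumn | 3.00 | 97.2 | 3.6 |
| autumn | 5.00 | 95.7 | 5.3 |
| autumn | 10.0 | 89.3 | 9.9 |
| autumn | 20.0 | 80.0 | 20.7 |
| autumn | 40.0 | 58.7 | 40.9 |
| spring | 3.00 | 97.2 | 3.0 |
| spring | 10.0 | 89.5 | 9.6 |
| spring | 15.0 | 85.3 | 15.3 |
| spring | 25.0 | 74.3 | 25.6 |
| spring | 40.0 | 59.6 | 40.4 |

(standard deviation of a reading: 0.5 percentage points)

- at the start none of the gas is in solution
- a reading or a percentage of product counts all its forms, free or not
- the earlier runs do not show the pH; that part of a forecast is a guess

- part of the electrophile that has reacted at 30 h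
- pH of the solution at 30 h

So I took the loss of electrophile in both runs as zero order, at one constant rate r, and read r from the last reading of each run as 0.204 mM/h. Integrating d[electrophile]/dt = −r gives a straight fall, and the part reacted at time t is t/τ, where the clearing time τ is 97.9 h: the charge of electrophile divided by r. Two times then stood against each other in the flask, τ and the 30 h asked, and since the asked time is shorter than τ, the line in my reckoning had not reached its end. My own reckoning gave 30.6%, provided that 2.00 mM of buffer acid, below the tested range, left r where it was.

The forecast said 30.6% and pH 7.7, the pH being a guess: “Less acid in the flask should not slow a transfer-limited reaction”.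

The flask gave 30.5% and pH 6.62.

    protonated nucleophile ⇌ nucleophile + acid, settled at all times (K = 5.00 × 10⁻⁷ M)
    electrophile + nucleophile → acid + product + leaving group (k = 370 /M/h)
    gas ⇌ nucleophile, rate k3*(csat - [nucleophile]) (kL = 0.140 /h)
    buffer acid ⇌ buffer base + acid, settled at all times (K = 1.00 × 10⁻⁶ M)
    crystals ⇌ product, rate k5*(cs5 - [product]) while solid is left; crystals form when [product] > cs5 (solubility = 0.280 mM, k = 1.10 /h)

Read back from the flask, t/c gives τ as 98.4 h, against my 97.9 h. At 30.0 h the nucleophile in the flask had a half-life of 0.13 h against the electrophile, far shorter than the 4.95 h half-time of the crossing of gas, the rate-limiting step. The nucleophile in the flask then stood at 0.0395 mM, against a saturation concentration of gas of 1.5 mM. For the neighbour flask charged with 12 mM of electrophile, the same r makes τ 58.8 h and t/τ 51.0%, and that flask gave 49.3%.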